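## Analysis of the target

The target 14 is an achiral 1,3-diarylpropane in which one aryl end (ring A) is also the 2-hydroxy-4-methoxyphenyl half of a benzophenone. Ring B is the 4-hydroxyphenyl group on the carbonyl carbon and ring C the 4-hydroxyphenyl group at the far end of the chain. Numbering ring A from the aroyl-bearing carbon, C1 carries the ketone, C2 the chelated hydroxyl, C4 the methoxy group and C5 the chain Ca–Cb–Cc, while C3 and C6 are CH. There is no stereocentre, so nothing stereochemical has to be set or related; every selectivity question is one of regio- or chemoselectivity. The sensitive groups are three phenols (one hydrogen-bonded to the carbonyl), one methyl ether that must stay distinct from them, and a doubly benzylic diaryl ketone that can be over-reduced by hydride or by hydrogenolysis. The difficulty lies in the 1,2,4,5-pattern of ring A with O2 and O4 differentiated, and in a saturated three-carbon tether between two electron-rich arenes that has no functional handle of its own. The plan rests on two facts: Ca is benzylic to C5, the ring A position para to O2 and ortho to O4 that electrophiles choose, and Cb–Cc can be carried as a triple bond whose ends are an sp3 benzylic carbon (Ca) and an sp2 carbon of ring C. A two-carbon acetylenic unit with two chemically different termini can therefore join a ring A benzylic electrophile to a ring C aryl halide, and the unsaturation is removed in the same hydrogenation that frees the phenols.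

## Retrosynthetic reasoning

**14 to 13.** No skeletal bond is cut in the first backward step. The saturated Cb–Cc bond of 14 is traced to a triple bond and the three phenols to benzyl ethers, which gives the tribenzyl alkyne 13. Benzyl is chosen because it leaves under the conditions that saturate the chain, so the end-game is one operation, and the methyl ether at O4 is inert to it. The forward reaction has to reduce the alkyne and cleave three O–benzyl bonds while leaving the diaryl ketone alone.

**13 to 9, 10 and 11.** The bonds cut are Ca–Cb and Cc–C(aryl) of ring C, on either side of the two alkyne carbons. These are the only two positions of the chain where a cross-coupling can be set up without extra functional groups: Ca is benzylic and Cc sits on an arene. Propiolic acid 10 supplies Cb and Cc, and its two ends differ in kind, an acidic C–H and a carboxylate. The aryl iodide 11 is joined first at the C–H end at room temperature to give the arylpropiolate 12, and the benzylic chloride 9 is joined second at the carboxyl end with decarboxylation on heating. Three simple pieces are thus united in one flask with two new C–C bonds. The forward reaction needs a base that the activated chloride 9 cannot alkylate, so an inorganic carbonate is used from the start and no amidine or amine base is present; 9 is made the limiting partner. The O2 hydroxyl must be capped in 9, because a free hydroxyl para to the chloromethyl group would let 9 collapse by 1,6-elimination of chloride under base.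

**9 to 8 to 7.** The C–Cl bond of 9 comes from the benzylic alcohol 8, and the C5–Ca bond of 8 is cut back to the aryl bromide 7 and a hydroxymethyl nucleophile in a palladium-catalysed cross-coupling. Electrophilic formylation of the bromine-free benzophenone was considered and set aside. That ring is deactivated by the aroyl group, Lewis-acid formylation endangers the chelating benzyl ether at O2, and the aldehyde would then have to be reduced next to a ketone. A bromide set at C5 earlier, followed by cross-coupling, delivers Ca at the alcohol oxidation level in one step with no regiochemical question.

**7 to 6 to 3 and 5 (from 4).** The ketone is taken back to the carbinol 6, and the bond between the carbinol carbon and ring B is cut to the aldehyde 3 and the aryl Grignard reagent 5, made from the bromide 4. The cut is placed there because ring A can be bought with its C1 carbon already in place as an aldehyde. An acylation of a ring A lacking that carbon would not distinguish the positions para to O2 and para to O4, and its acid promoter would strip benzyl ethers. The forward steps need a Grignard addition that leaves the C5 bromide alone and a neutral oxidation of an acid-sensitive, electron-rich benzhydrol.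

**3 to 2 to 1.** The O2–benzyl bond and then the C5–Br bond are removed, which leads to 2-hydroxy-4-methoxybenzaldehyde 1. In 1 the hydroxyl (para), the methoxy group (ortho) and the formyl group (meta) all direct an electrophile to C5, so the bromination to 2 is the point at which the regiochemistry of the chain attachment is fixed. The benzyl ether is put on before the Grignard step so that no equivalent of 5 is spent on a phenol and no ortho-hydroxy benzhydrol, which would readily lose water across the ring, is formed. Compound 1 already holds the O2/O4 differentiation: the methyl ether is bought, not made.

## Alternatives that were turned down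

**Alternative 1:** Ring A is built by cutting C1–C2 and C5–C6. In the forward key step the vinylogous silyl ketene acetal A1, a 1,3-dimethoxy-1-silyloxy diene that carries the arylpropyl chain at its nucleophilic terminus, would add across the terminal aryl ynone A2. The adduct would aromatise by eliminating the acetal methoxy group, giving the bis-silyl ether A3, and desilylation would then give 14.
- For it: the cycloaddition is convergent, its regiochemistry follows from the polarity of both partners, O2 emerges free and O4 methylated without any protecting-group decision, and the final deprotection does not endanger the ketone. On these points it is as strong as or stronger than the chosen route, whose hydrogenation has to spare the carbonyl group.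
- Against it: A1 is not a catalogue compound and needs a multistep preparation in which the whole chain is already installed. It is hydrolytically labile, would be used as a mixture of double-bond isomers, and dienes of this type substituted at the reacting terminus are sluggish. A2 is prone to polymerisation and to open-chain conjugate addition instead of ring closure.
- Comparison: the chosen strategy builds no ring. Ring A is purchased with its oxygen pattern, and the two demanding C–C bonds are cross-couplings between stable, storable partners, so the risk is concentrated in one step whose components can each be made in quantity.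

**Alternative 2:** Ring A is cut at C1–C6 and C3–C4 at the cyclohexane-1,3-dione oxidation level. In the forward key step the central carbon of the aryl β-diketone A4 would add in a Michael reaction to the 2-alkylacrylate A5, and the methyl carbon of the derived dianion would then close the ring by Claisen condensation onto the ester, giving the triketone A6. A6 would have to be dehydrogenated, methylated at O4 and debenzylated.
- For it: A4 and A5 are made from cheap materials, no palladium is needed before the last step, and the positions of the aroyl group and the chain are fixed by construction. On raw-material cost it is as strong as or stronger than the chosen route.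
- Against it: α-alkyl acrylates are poor acceptors for a doubly stabilised carbon nucleophile, so the addition is reversible. The ring closure needs a second, much stronger base regime in the presence of an acidic methine and can acylate on oxygen. A6 is at the wrong oxidation level, so three further steps follow the key step, one of them an oxidation of a triketone with benzylic positions nearby. The stereocentre of A6 is formed without control, which does not matter since it is lost on aromatisation.
- Comparison: the chosen strategy works at the arene oxidation level from the first step, needs one step after the key step instead of three, and never has to install the O4 methyl group.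

**Alternative 3:** Ring A is cut at C1–C6 and traced to the 2-phenacyl-5-alkyl-4-pyranone A7. In the forward key step aqueous base would add to the unsubstituted C6 of A7, the ring would open to a polycarbonyl chain, and the phenacyl methylene would condense with the unmasked C6 aldehyde to give the resorcinol A8. Selective methylation at O4 and debenzylation would follow.
- For it: ring A arises already aromatic with no oxidant and no transition metal, and the substitution pattern is encoded in A7. On these points it is stronger than the chosen route.
- Against it: A7 is itself a multistep target, a 4-pyranone with a free C6, a chain at C5 and an acylated side arm at C2. The opened chain has other ways to reclose, back to a pyranone or through its central methylene onto the aryl ketone. A8 has O2 and O4 both free, so a selective methylation must be added, helped only by the chelation of O2, and the final hydrogenolysis carries the same ketone risk as in the chosen route.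
- Comparison: the chosen strategy is shorter because ring A with its O4 methyl ether is bought, and each of its bond-forming steps has one possible regiochemical outcome.

Key step: step 7

## Route

Step 1
Reactants: 1 2-hydroxy-4-methoxybenzaldehyde
Product: 2 5-bromo-2-hydroxy-4-methoxybenzaldehyde
Conditions: NBS (1.0 equiv), MeCN, 0 °C to rt
Reagents that add atoms: N-bromosuccinimide, O=C1CCC(=O)N1Br
Why: Electrophilic aromatic bromination; C5 is para to the hydroxyl, ortho to the methoxy group, meta to the formyl group and less hindered than C3, which lies between the two oxygens. One equivalent of NBS at low temperature should stop at the monobromide.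

Step 2
Reactants: 2 5-bromo-2-hydroxy-4-methoxybenzaldehyde
Product: 3 2-(benzyloxy)-5-bromo-4-methoxybenzaldehyde
Conditions: BnBr, K2CO3, DMF, 60 °C
Reagents that add atoms: benzyl bromide, BrCc1ccccc1
Why: Williamson ether synthesis on the phenoxide, which is alkylated cleanly in DMF although it is hydrogen-bonded to the aldehyde. Capping O2 here saves an equivalent of 5 in step 3 and keeps a free ortho-hydroxy benzhydrol out of the route.

Step 3
Reactants: 3 2-(benzyloxy)-5-bromo-4-methoxybenzaldehyde; 4 1-(benzyloxy)-4-bromobenzene
Product: 6 [2-(benzyloxy)-5-bromo-4-methoxyphenyl][4-(benzyloxy)phenyl]methanol (racemic), via [4-(benzyloxy)phenyl]magnesium bromide 5 (not isolated)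
Conditions: 4 (1.3 equiv), Mg, THF, reflux; solution of 5 decanted onto 3, THF, −20 to 0 °C; aq NH4Cl
Reagents that add atoms: none
Why: Grignard formation and 1,2-addition of the aryl Grignard reagent to the aldehyde; the C5 bromide is inert to an aryl Grignard reagent at 0 °C. The carbinol stereocentre is formed racemic and is removed in step 4.

Step 4
Reactants: 6 [2-(benzyloxy)-5-bromo-4-methoxyphenyl][4-(benzyloxy)phenyl]methanol
Product: 7 [2-(benzyloxy)-5-bromo-4-methoxyphenyl][4-(benzyloxy)phenyl]methanone
Conditions: MnO2 (activated, excess), CH2Cl2, rt
Reagents that add atoms: none
Why: MnO2 oxidation of a doubly benzylic secondary alcohol to the diaryl ketone; the neutral conditions suit an electron-rich benzhydrol that would ionise under acid.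

Step 5
Reactants: 7 [2-(benzyloxy)-5-bromo-4-methoxyphenyl][4-(benzyloxy)phenyl]methanone
Product: 8 [2-(benzyloxy)-5-(hydroxymethyl)-4-methoxyphenyl][4-(benzyloxy)phenyl]methanone
Conditions: K[AcOCH2BF3] (1.5 equiv), Pd(dba)2 (cat.), RuPhos (cat.), Na2CO3, 1,4-dioxane–H2O (10:1), 100 °C
Reagents that add atoms: potassium (acetoxymethyl)trifluoroborate, CC(=O)OC[B-](F)(F)F.[K+]
Why: Suzuki–Miyaura coupling of the aryl bromide with an acetoxymethyl trifluoroborate as hydroxymethyl anion equivalent; the acetate protects the organopalladium intermediate and is hydrolysed by the aqueous carbonate in the same flask. The electron-rich dialkylbiarylphosphine promotes oxidative addition at the electron-rich, ortho-substituted C5–Br bond, and the ketone and benzyl ethers are inert.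

Step 6
Reactants: 8 [2-(benzyloxy)-5-(hydroxymethyl)-4-methoxyphenyl][4-(benzyloxy)phenyl]methanone
Product: 9 [2-(benzyloxy)-5-(chloromethyl)-4-methoxyphenyl][4-(benzyloxy)phenyl]methanone
Conditions: SOCl2 (1.2 equiv), CH2Cl2, 0 °C; evaporate and use at once
Reagents that add atoms: thionyl chloride, O=S(Cl)Cl
Why: Deoxychlorination of a primary benzylic alcohol through its chlorosulfite. The by-products are gases, so the activated chloride can be carried on after evaporation without chromatography.

Step 7
Reactants: 10 propiolic acid; 11 1-(benzyloxy)-4-iodobenzene; 9 [2-(benzyloxy)-5-(chloromethyl)-4-methoxyphenyl][4-(benzyloxy)phenyl]methanone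
Product: 13 [2-(benzyloxy)-5-{3-[4-(benzyloxy)phenyl]prop-2-yn-1-yl}-4-methoxyphenyl][4-(benzyloxy)phenyl]methanone, via cesium 3-[4-(benzyloxy)phenyl]prop-2-ynoate 12 (not isolated)
Conditions: 10 (1.2 equiv), 11 (1.25 equiv), Pd(PPh3)2Cl2 (cat.), CuI (cat.), Cs2CO3 (4 equiv), THF–MeCN, rt, argon; then 9 (1.0 equiv), Pd(OAc)2 (cat.), XPhos (cat.), 75 °C
Reagents that add atoms: none
Why: In the first stage Pd(PPh3)2Cl2 is reduced in the flask to zerovalent palladium, which adds into the C–I bond of 11; the copper acetylide formed from the propiolate C–H end, copper iodide (CuI) and carbonate transmetallates, and reductive elimination makes the Cc–aryl bond of 12 (Sonogashira coupling of propiolic acid with an aryl iodide). At room temperature the carboxylate end is untouched because extrusion of carbon dioxide from an alkynoate needs heat, so the order of the two termini is fixed by temperature and by adding 9 only after 11 is consumed. In the second stage zerovalent palladium carrying XPhos adds into the benzylic C–Cl bond of 9, chloride on palladium is exchanged for the carboxylate of 12, loss of carbon dioxide gives a benzyl(alkynyl)palladium species, and reductive elimination forms Ca–Cb; the closest known reaction type is the palladium-catalysed decarboxylative coupling of arylpropiolic acids with benzyl halides, and the same two-stage use of propiolic acid is known with a second aryl halide. No ring is closed and no stereocentre is formed. The selectivity needed is between the two alkyne termini and between C- and O-benzylation of the carboxylate: cesium carbonate is the only base from the start, since an amidine or unhindered amine base would be N-benzylated by the activated chloride 9, and a sulfoxide solvent is avoided because it would oxidise 9. Two side paths lead back to 13: the benzylic ester from O-alkylation can ionise again on zerovalent palladium and decarboxylate, and any terminal arylalkyne from copper-induced protodecarboxylation couples with 9 under the same palladium, XPhos and carbonate conditions. Base-induced migration of the triple bond to the 1,3-diarylallene is of no consequence, because step 8 saturates the chain.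

Step 8
Reactants: 13 [2-(benzyloxy)-5-{3-[4-(benzyloxy)phenyl]prop-2-yn-1-yl}-4-methoxyphenyl][4-(benzyloxy)phenyl]methanone
Product: 14 {2-hydroxy-5-[3-(4-hydroxyphenyl)propyl]-4-methoxyphenyl}(4-hydroxyphenyl)methanone
Conditions: H2 (1 atm), 10% Pd/C, EtOAc–MeOH, rt; stopped after uptake of five equivalents
Reagents that add atoms: none
Why: Heterogeneous catalytic hydrogenation saturates the Cb–Cc triple bond (or an allene isomer) and hydrogenolyses the three aryl benzyl ethers. The diaryl ketone is conjugated with two oxygen-bearing rings and chelated by the freed O2 hydroxyl, so under neutral conditions at atmospheric pressure it should be reduced far more slowly.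

## Compound list

1 | 2-hydroxy-4-methoxybenzaldehyde | COc1ccc(C=O)c(O)c1 | starting material
2 | 5-bromo-2-hydroxy-4-methoxybenzaldehyde | COc1cc(O)c(C=O)cc1Br | intermediate
3 | 2-(benzyloxy)-5-bromo-4-methoxybenzaldehyde | COc1cc(OCc2ccccc2)c(C=O)cc1Br | intermediate
4 | 1-(benzyloxy)-4-bromobenzene | Brc1ccc(OCc2ccccc2)cc1 | starting material
5 | [4-(benzyloxy)phenyl]magnesium bromide (formed in the flask, not isolated) | Br[Mg]c1ccc(OCc2ccccc2)cc1 | intermediate
6 | [2-(benzyloxy)-5-bromo-4-methoxyphenyl][4-(benzyloxy)phenyl]methanol (racemic) | COc1cc(OCc2ccccc2)c(C(O)c2ccc(OCc3ccccc3)cc2)cc1Br | intermediate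
7 | [2-(benzyloxy)-5-bromo-4-methoxyphenyl][4-(benzyloxy)phenyl]methanone | COc1cc(OCc2ccccc2)c(C(=O)c2ccc(OCc3ccccc3)cc2)cc1Br | intermediate
8 | [2-(benzyloxy)-5-(hydroxymethyl)-4-methoxyphenyl][4-(benzyloxy)phenyl]methanone | COc1cc(OCc2ccccc2)c(C(=O)c2ccc(OCc3ccccc3)cc2)cc1CO | intermediate
9 | [2-(benzyloxy)-5-(chloromethyl)-4-methoxyphenyl][4-(benzyloxy)phenyl]methanone | COc1cc(OCc2ccccc2)c(C(=O)c2ccc(OCc3ccccc3)cc2)cc1CCl | intermediate
10 | propiolic acid (prop-2-ynoic acid) | C#CC(=O)O | starting material
11 | 1-(benzyloxy)-4-iodobenzene | Ic1ccc(OCc2ccccc2)cc1 | starting material
12 | cesium 3-[4-(benzyloxy)phenyl]prop-2-ynoate (formed in the flask, not isolated) | [Cs+].[O-]C(=O)C#Cc1ccc(OCc2ccccc2)cc1 | intermediate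
13 | [2-(benzyloxy)-5-{3-[4-(benzyloxy)phenyl]prop-2-yn-1-yl}-4-methoxyphenyl][4-(benzyloxy)phenyl]methanone | COc1cc(OCc2ccccc2)c(C(=O)c2ccc(OCc3ccccc3)cc2)cc1CC#Cc1ccc(OCc2ccccc2)cc1 | intermediate
14 | {2-hydroxy-5-[3-(4-hydroxyphenyl)propyl]-4-methoxyphenyl}(4-hydroxyphenyl)methanone | COc1cc(O)c(C(=O)c2ccc(O)cc2)cc1CCCc1ccc(O)cc1 | target

## Step count and least certain steps

Total step count: 8. Longest linear sequence: 8 steps (1, 2, 3, 6, 7, 8, 9, 13, 14); compounds 4, 10 and 11 enter as purchased materials.

**Step 7 (key step).** The most likely failure is consumption of the benzylic chloride outside the catalytic cycle: O-benzylation of the carboxylate without re-entry, attack by carbonate or adventitious water, or self-alkylation of the electron-rich ring. Homocoupling in the first stage and a second benzylation at the doubly activated Ca–H of the product are further risks. These are plausible because 9 is a 2,4-dioxygenated benzylic chloride and the decarboxylation needs heat. The fallback sets out from 9 and returns at 13. Compound 9 would be coupled with the purchased terminal alkyne 1-(benzyloxy)-4-ethynylbenzene F1 under PdCl2(MeCN)2, XPhos and Cs2CO3 in MeCN at 65 °C, with no copper. This is a known palladium-catalysed alkynylation of benzylic chlorides that forms Ca–Cb directly, with no carboxylate in the flask and no decarboxylation.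

**Step 8.** Over-reduction of the diaryl ketone to the benzhydrol or further may compete, because the chelation-shielded O2 benzyl ether is the slowest to cleave and prolongs exposure to the catalyst. The fallback sets out from 13 and returns at 14 without hydrogen on a metal surface. Diimide generated from TsNHNH2 and NaOAc in refluxing aqueous DME would saturate the triple bond to give the tribenzyl ether [2-(benzyloxy)-5-{3-[4-(benzyloxy)phenyl]propyl}-4-methoxyphenyl][4-(benzyloxy)phenyl]methanone F2. BCl3 with pentamethylbenzene as cation trap in CH2Cl2 at −78 °C would then cleave the three benzyl ethers, leaving the non-chelated methyl ether and the ketone untouched.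

**Step 5.** Protodebromination and slow oxidative addition at the electron-rich, ortho-substituted bromide may outrun transmetallation of the trifluoroborate, and hydrolysis of the acetate may stay incomplete. The fallback sets out from 7 and returns at 8. Palladium-catalysed reductive carbonylation (Pd(OAc)2, di(1-adamantyl)-n-butylphosphine, TMEDA, CO/H2, toluene, 100 °C) would give the aldehyde 4-(benzyloxy)-5-[4-(benzyloxy)benzoyl]-2-methoxybenzaldehyde F3. NaBH4 in THF–MeOH at −20 °C would then reduce the aldehyde ahead of the hindered, electron-rich diaryl ketone.

**Step 6.** The activated benzylic chloride may decompose by hydrolysis or by acid-promoted self-condensation during concentration or storage. The fallback sets out from 8, bypasses 9 and returns at 13. The acid 3-[4-(benzyloxy)phenyl]prop-2-ynoic acid F4 would be isolated from 10 and 11 by the first stage of step 7 with acidic work-up. It would be joined to 8 by Mitsunobu esterification (PPh3, DIAD, THF, 0 °C) to give the ester {4-(benzyloxy)-5-[4-(benzyloxy)benzoyl]-2-methoxyphenyl}methyl 3-[4-(benzyloxy)phenyl]prop-2-ynoate F5. Heating F5 with Pd(PPh3)4 in toluene at 110 °C should ionise the benzylic C–O bond, release carbon dioxide and form Ca–Cb by reductive elimination. This is the known decarboxylative benzylation of alkynes from benzylic alkynoates, which favours electron-rich benzylic esters.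

## Further compounds

F1 | step 7 | 1-(benzyloxy)-4-ethynylbenzene (purchased) | C#Cc1ccc(OCc2ccccc2)cc1
F2 | step 8 | [2-(benzyloxy)-5-{3-[4-(benzyloxy)phenyl]propyl}-4-methoxyphenyl][4-(benzyloxy)phenyl]methanone | COc1cc(OCc2ccccc2)c(C(=O)c2ccc(OCc3ccccc3)cc2)cc1CCCc1ccc(OCc2ccccc2)cc1
F3 | step 5 | 4-(benzyloxy)-5-[4-(benzyloxy)benzoyl]-2-methoxybenzaldehyde | COc1cc(OCc2ccccc2)c(C(=O)c2ccc(OCc3ccccc3)cc2)cc1C=O
F4 | step 6 | 3-[4-(benzyloxy)phenyl]prop-2-ynoic acid | OC(=O)C#Cc1ccc(OCc2ccccc2)cc1
F5 | step 6 | {4-(benzyloxy)-5-[4-(benzyloxy)benzoyl]-2-methoxyphenyl}methyl 3-[4-(benzyloxy)phenyl]prop-2-ynoate | COc1cc(OCc2ccccc2)c(C(=O)c2ccc(OCc3ccccc3)cc2)cc1COC(=O)C#Cc1ccc(OCc2ccccc2)cc1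
A1 | alternative 1 | tert-butyl{4-[5,7-dimethoxy-7-(trimethylsilyloxy)hepta-4,6-dien-1-yl]phenoxy}dimethylsilane (double-bond geometry not defined) | COC(=CC(OC)=CCCCc1ccc(O[Si](C)(C)C(C)(C)C)cc1)O[Si](C)(C)C
A2 | alternative 1 | 1-(4-{[tert-butyl(dimethyl)silyl]oxy}phenyl)prop-2-yn-1-one | C#CC(=O)c1ccc(O[Si](C)(C)C(C)(C)C)cc1
A3 | alternative 1 | {5-[3-(4-{[tert-butyl(dimethyl)silyl]oxy}phenyl)propyl]-2-hydroxy-4-methoxyphenyl}(4-{[tert-butyl(dimethyl)silyl]oxy}phenyl)methanone | COc1cc(O)c(C(=O)c2ccc(O[Si](C)(C)C(C)(C)C)cc2)cc1CCCc1ccc(O[Si](C)(C)C(C)(C)C)cc1
A4 | alternative 2 | 1-[4-(benzyloxy)phenyl]butane-1,3-dione | CC(=O)CC(=O)c1ccc(OCc2ccccc2)cc1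
A5 | alternative 2 | methyl 5-[4-(benzyloxy)phenyl]-2-methylidenepentanoate | C=C(CCCc1ccc(OCc2ccccc2)cc1)C(=O)OC
A6 | alternative 2 | 4-[4-(benzyloxy)benzoyl]-6-{3-[4-(benzyloxy)phenyl]propyl}cyclohexane-1,3-dione in its chelated enol form (racemic, one enantiomer drawn) | OC1=C(C(=O)c2ccc(OCc3ccccc3)cc2)C[C@@H](CCCc2ccc(OCc3ccccc3)cc2)C(=O)C1
A7 | alternative 3 | 2-{2-[4-(benzyloxy)phenyl]-2-oxoethyl}-5-{3-[4-(benzyloxy)phenyl]propyl}-4H-pyran-4-one | O=C(Cc1cc(=O)c(CCCc2ccc(OCc3ccccc3)cc2)co1)c1ccc(OCc2ccccc2)cc1
A8 | alternative 3 | [4-(benzyloxy)phenyl](5-{3-[4-(benzyloxy)phenyl]propyl}-2,4-dihydroxyphenyl)methanone | O=C(c1ccc(OCc2ccccc2)cc1)c1cc(CCCc2ccc(OCc3ccccc3)cc2)c(O)cc1O
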